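**Retrosynthetic overview**
- Feature: ring carbons C5–C4–C3 of the oxolane plus the exocyclic hydroxymethyl carbon C6 form a four-carbon chain with oxygen at both ends (O1 on C5, OH on C6). Read as an aldehyde-acid, this chain is the skeleton of a 5-alkoxyfuran-2(5H)-one whose β-carbon C4 carries the ketone carbon C7 and whose α-carbon C3 carries the aryl carbinol carbon C2.
- Key disconnections: C4–C7 (conjugate addition of a lithiated aryl dithiane as aroyl anion) and C2–C3 (aldol trapping of the lactone enolate by 3,4,5-trimethoxybenzaldehyde), made in one pot on (5S)-5-(d-menthyloxy)furan-2(5H)-one. Its acetal carbon C5 is the only stereocentre brought in, and it relays to C4, C3 and C2.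
- Ring order: the butenolide ring is built first (furfural photooxygenation, menthol acetalisation) and serves only as a template. The oxolane ring (O1, C2–C5) is closed afterwards through O1–C5 by acid transacetalisation, which opens the lactone at the same time.
- Finish: C5 acetal to CH2, C6 ester to CH2OH, dithiane to the C7 ketone, then equilibration of C4 (α to the ketone) from cis to trans.

Key step: step 4

Assumption: the target locants (O1, C2 aryl-bearing, C3 bearing C6, C4 bearing C7, C5) are used for every intermediate, Ar = 3,4,5-trimethoxyphenyl, and the target is (2S,3S,4R), that is 2,3-cis and 3,4-trans; because C4 ends α to a ketone it is set last under thermodynamic control, so its configuration in earlier intermediates need not match the target.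

**Route**

Step 1
Reactants: 1 furfural
Product: 3 5-hydroxyfuran-2(5H)-one (racemic), via furfural endoperoxide 2 (not isolated)
Conditions: O2, rose bengal (C20H2Cl4I4Na2O5, cat.), MeOH, visible light, 15–20 °C
Reagents that add atoms: oxygen, O=O
Why: dye-sensitised photooxygenation of a furan, in which singlet oxygen adds across C2/C5 in a [4+2] cycloaddition to give endoperoxide 2, which methanol should cleave at the formyl group with loss of methyl formate to leave the racemic hydroxybutenolide.

Step 2
Reactants: 3 5-hydroxyfuran-2(5H)-one; 4 d-menthol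
Product: 6 (5S)-5-(d-menthyloxy)furan-2(5H)-one, via 5R epimer 5 (not isolated)
Conditions: camphor-10-sulfonic acid (cat.), toluene, reflux, azeotropic removal of water; crystallisation from petroleum ether, −20 °C; mother liquor re-equilibrated with cat. p-TsOH and recrystallised
Reagents that add atoms: none
Why: acid-catalysed acetalisation of the cyclic hemiacetal should give both C5 epimers, and since the acetal centre is labile under the acid, the 5S epimer (expected to be the less soluble one) is collected by crystallisation while epimer 5 in the mother liquor is re-equilibrated and recycled, which sets C5.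

Step 3
Reactants: 7 3,4,5-trimethoxybenzaldehyde; 8 propane-1,3-dithiol
Product: 9 2-(3,4,5-trimethoxyphenyl)-1,3-dithiane
Conditions: BF3·OEt2 (cat.), CH2Cl2, 0 °C to rt
Reagents that add atoms: none
Why: Lewis acid-catalysed dithioacetalisation of an aromatic aldehyde, which turns the formyl carbon (the future C7) into a masked acyl anion.

Step 4
Reactants: 9 2-(3,4,5-trimethoxyphenyl)-1,3-dithiane; 6 (5S)-5-(d-menthyloxy)furan-2(5H)-one; 7 3,4,5-trimethoxybenzaldehyde
Product: 13 (3R,4S,5S)-3-[(S)-hydroxy(3,4,5-trimethoxyphenyl)methyl]-5-(d-menthyloxy)-4-[2-(3,4,5-trimethoxyphenyl)-1,3-dithian-2-yl]oxolan-2-one, via lithiated dithiane 10 (not isolated), via lithium lactone enolate 11 (not isolated), via lithium aldolate 12 (not isolated)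
Conditions: 9, n-BuLi, THF, −78 to −20 °C; then 6, THF, −78 °C; then 7, THF, −78 °C; AcOH, −78 °C
Reagents that add atoms: none
Why: Lithiated dithiane 10, a soft acyl-anion equivalent for C7, should add 1,4 to butenolide 6 at C4 on the face opposite the C5 menthyloxy group (C4–C7 bond), and the resulting lithium enolate 11 should add through C3 to aldehyde 7 on the ring face opposite the new dithianyl group (C2–C3 bond) to give aldolate 12, which is protonated with AcOH at −78 °C before retro-aldol equilibration can set in. This is a tandem Michael addition–aldol reaction of the type known for lithiated 2-aryl-1,3-dithianes and 5-alkoxyfuran-2(5H)-ones with electrophile trapping; no ring is closed, the lactone acting only as a template. C4 is controlled by the acetal centre C5 (anti addition), C3 by C4 (trans trapping of the planar enolate), and C2 by the enolate geometry: the ring fixes C4 trans to the O–Li bond, so a closed six-membered lithium chair with the aryl group equatorial should give the anti aldol, the 2S carbinol that maps onto the 2,3-cis oxolane. The step needs 1,4- over 1,2-addition, which the sulfur-stabilised anion in THF at low temperature should secure, and anti over syn aldol selectivity, which rests on the chair preference alone and is the weakest control element, so the carbinol epimers are to be separated by chromatography.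

Step 5
Reactants: 13 (3R,4S,5S)-3-[(S)-hydroxy(3,4,5-trimethoxyphenyl)methyl]-5-(d-menthyloxy)-4-[2-(3,4,5-trimethoxyphenyl)-1,3-dithian-2-yl]oxolan-2-one
Product: 14 methyl (2S,3R,4S)-5-methoxy-2-(3,4,5-trimethoxyphenyl)-4-[2-(3,4,5-trimethoxyphenyl)-1,3-dithian-2-yl]oxolane-3-carboxylate (mixture of C5 anomers)
Conditions: camphor-10-sulfonic acid (0.2 equiv), dry MeOH, rt to 40 °C; then NaHCO3
Reagents that add atoms: methanol, CO
Why: acid methanolysis of the γ-alkoxy lactone (transacetalisation plus Fischer esterification) should ionise C5 with release of the C6 acid, the C2 hydroxyl capturing the C5 oxocarbenium ion in a 5-exo closure while menthol is exchanged for methanol and the acid is esterified; the C2–O bond is never broken, so C2 is retained, and the C5 anomer mixture and any open-chain dimethyl acetal converge in step 6.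

Step 6
Reactants: 14 methyl (2S,3R,4S)-5-methoxy-2-(3,4,5-trimethoxyphenyl)-4-[2-(3,4,5-trimethoxyphenyl)-1,3-dithian-2-yl]oxolane-3-carboxylate
Product: 15 methyl (2S,3R,4S)-2-(3,4,5-trimethoxyphenyl)-4-[2-(3,4,5-trimethoxyphenyl)-1,3-dithian-2-yl]oxolane-3-carboxylate
Conditions: Et3SiH, BF3·OEt2, CH2Cl2, −78 to −30 °C
Reagents that add atoms: none
Why: ionic hydrogenation of a cyclic acetal, in which BF3·OEt2 ionises the C5–OMe bond to the ring oxocarbenium ion and Et3SiH reduces it to CH2, while the benzylic ring ether at C2, the ester and the dithiane should be inert at low temperature.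

Step 7
Reactants: 15 methyl (2S,3R,4S)-2-(3,4,5-trimethoxyphenyl)-4-[2-(3,4,5-trimethoxyphenyl)-1,3-dithian-2-yl]oxolane-3-carboxylate
Product: 16 [(2S,3S,4S)-2-(3,4,5-trimethoxyphenyl)-4-[2-(3,4,5-trimethoxyphenyl)-1,3-dithian-2-yl]oxolan-3-yl]methanol
Conditions: LiAlH4, THF, 0 °C; then aqueous work-up
Reagents that add atoms: none
Why: hydride reduction of the ester to the primary alcohol should be much faster than enolisation, so C3 is kept and is no longer epimerisable once C6 is a carbinol (the descriptor changes from R to S only through the priority change).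

Step 8
Reactants: 16 [(2S,3S,4S)-2-(3,4,5-trimethoxyphenyl)-4-[2-(3,4,5-trimethoxyphenyl)-1,3-dithian-2-yl]oxolan-3-yl]methanol
Product: 17 (2S,3S,4S)-3-(hydroxymethyl)-4-(3,4,5-trimethoxybenzoyl)-2-(3,4,5-trimethoxyphenyl)oxolane (the all-cis C4 epimer of the target)
Conditions: HgO, BF3·OEt2, THF/H2O (85:15), rt
Reagents that add atoms: water, O
Why: mercury-assisted hydrolysis of the dithiane (thiophilic dethioacetalisation) should unmask the C7 aryl ketone without touching the aryl ethers, the benzylic ring ether or the free alcohol.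

Step 9
Reactants: 17 (2S,3S,4S)-3-(hydroxymethyl)-4-(3,4,5-trimethoxybenzoyl)-2-(3,4,5-trimethoxyphenyl)oxolane
Product: 18 (2S,3S,4R)-3-(hydroxymethyl)-4-(3,4,5-trimethoxybenzoyl)-2-(3,4,5-trimethoxyphenyl)oxolane (target, CNP0148560.1)
Conditions: DBU (0.5 equiv), CH2Cl2, rt
Reagents that add atoms: none
Why: base-mediated epimerisation through the ketone enolate, in which C4 is the only acidic stereocentre and the crowded all-cis isomer should relax under thermodynamic control to the 3,4-trans (4R) arrangement while C2 and C3 stay fixed.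

**Compound list**
1 | furfural (furan-2-carbaldehyde) | O=Cc1ccco1 | starting material
2 | furfural endoperoxide (2,3,7-trioxabicyclo[2.2.1]hept-5-ene-1-carbaldehyde) | O=CC12C=CC(OO1)O2 | intermediate
3 | 5-hydroxyfuran-2(5H)-one (racemic) | O=C1C=CC(O)O1 | intermediate
4 | d-menthol, (1S,2R,5S)-2-isopropyl-5-methylcyclohexan-1-ol | O[C@H]1C[C@@H](C)CC[C@@H]1C(C)C | starting material
5 | (5R)-5-(d-menthyloxy)furan-2(5H)-one | O=C1C=C[C@H](O[C@H]2C[C@@H](C)CC[C@@H]2C(C)C)O1 | intermediate
6 | (5S)-5-(d-menthyloxy)furan-2(5H)-one | O=C1C=C[C@@H](O[C@H]2C[C@@H](C)CC[C@@H]2C(C)C)O1 | intermediate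
7 | 3,4,5-trimethoxybenzaldehyde | COc1cc(C=O)cc(OC)c1OC | starting material
8 | propane-1,3-dithiol | SCCCS | starting material
9 | 2-(3,4,5-trimethoxyphenyl)-1,3-dithiane | COc1cc(C2SCCCS2)cc(OC)c1OC | intermediate
10 | 2-lithio-2-(3,4,5-trimethoxyphenyl)-1,3-dithiane | COc1cc(C2([Li])SCCCS2)cc(OC)c1OC | intermediate
11 | lithium enolate of (4S,5S)-5-(d-menthyloxy)-4-[2-(3,4,5-trimethoxyphenyl)-1,3-dithian-2-yl]oxolan-2-one | [Li]OC1=C[C@H](C2(c3cc(OC)c(OC)c(OC)c3)SCCCS2)[C@@H](O[C@H]4C[C@@H](C)CC[C@@H]4C(C)C)O1 | intermediate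
12 | lithium alkoxide of 13 (lithium aldolate) | O=C1O[C@H](O[C@H]2C[C@@H](C)CC[C@@H]2C(C)C)[C@@H](C3(c4cc(OC)c(OC)c(OC)c4)SCCCS3)[C@@H]1[C@H](O[Li])c1cc(OC)c(OC)c(OC)c1 | intermediate
13 | (3R,4S,5S)-3-[(S)-hydroxy(3,4,5-trimethoxyphenyl)methyl]-5-(d-menthyloxy)-4-[2-(3,4,5-trimethoxyphenyl)-1,3-dithian-2-yl]oxolan-2-one | O=C1O[C@H](O[C@H]2C[C@@H](C)CC[C@@H]2C(C)C)[C@@H](C3(c4cc(OC)c(OC)c(OC)c4)SCCCS3)[C@@H]1[C@H](O)c1cc(OC)c(OC)c(OC)c1 | intermediate
14 | methyl (2S,3R,4S)-5-methoxy-2-(3,4,5-trimethoxyphenyl)-4-[2-(3,4,5-trimethoxyphenyl)-1,3-dithian-2-yl]oxolane-3-carboxylate (C5 anomers) | COc1cc(C2(SCCCS2)[C@@H]3C(OC)O[C@H](c4cc(OC)c(OC)c(OC)c4)[C@@H]3C(=O)OC)cc(OC)c1OC | intermediate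
15 | methyl (2S,3R,4S)-2-(3,4,5-trimethoxyphenyl)-4-[2-(3,4,5-trimethoxyphenyl)-1,3-dithian-2-yl]oxolane-3-carboxylate | COc1cc(C2(SCCCS2)[C@@H]3CO[C@H](c4cc(OC)c(OC)c(OC)c4)[C@@H]3C(=O)OC)cc(OC)c1OC | intermediate
16 | [(2S,3S,4S)-2-(3,4,5-trimethoxyphenyl)-4-[2-(3,4,5-trimethoxyphenyl)-1,3-dithian-2-yl]oxolan-3-yl]methanol | COc1cc(C2(SCCCS2)[C@@H]3CO[C@H](c4cc(OC)c(OC)c(OC)c4)[C@@H]3CO)cc(OC)c1OC | intermediate
17 | (2S,3S,4S)-3-(hydroxymethyl)-4-(3,4,5-trimethoxybenzoyl)-2-(3,4,5-trimethoxyphenyl)oxolane | COc1cc(C(=O)[C@@H]2CO[C@H](c3cc(OC)c(OC)c(OC)c3)[C@@H]2CO)cc(OC)c1OC | intermediate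
18 | (2S,3S,4R)-3-(hydroxymethyl)-4-(3,4,5-trimethoxybenzoyl)-2-(3,4,5-trimethoxyphenyl)oxolane | COc1cc(C(=O)[C@H]2CO[C@H](c3cc(OC)c(OC)c(OC)c3)[C@@H]2CO)cc(OC)c1OC | target

**Step count**
Total steps: 9. Longest linear sequence: 8 steps (1, 2, 4, 5, 6, 7, 8, 9 from furfural); step 3 is a one-step branch.

**Steps most likely to fail**

Step 4. The closed lithium chair may discriminate poorly between anti and syn aldol addition, or the aldolate may equilibrate by retro-aldol before the quench, so that much of the material carries the wrong C2 configuration. Fallback: C2 is reset by hydride delivery instead of by the aldol. It sets out from 6, 9 and 7 through the syn-aldol epimer F1 that step 4 forms beside 13 and that is separated by chromatography. LiAlH4 in THF at 0 °C should reduce the lactone and the acetal carbon of F1 to the 2R triol F2 with release of d-menthol. Activated MnO2 in CH2Cl2 should oxidise only the benzylic carbinol to the keto diol F3, which is expected to rest as its cyclic hemiketal with the C5 hydroxyl. Et3SiH and BF3·OEt2 in CH2Cl2 at −78 °C should then reduce the 2-aryl oxocarbenium ion on the face opposite the cis-disposed C3 and C4 substituents, placing the aryl group cis to both. This comes back to the route at 16.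

Step 5. Under protic acid the benzylic C2–O bond may ionise (epimerisation or methyl ether formation at C2), the β-hydroxy lactone may dehydrate, or the crowded all-cis oxolane may fail to close. Fallback: the ring is closed from the C5 oxygen onto C2 without any protic acid acting on the carbinol. It sets out from 13, which LiAlH4 in THF should reduce to the 2S triol F4 with release of d-menthol. MnO2 oxidation of the benzylic carbinol converges on the keto diol F3 described above, and Et3SiH with BF3·OEt2 at −78 °C should reduce its hemiketal to the all-cis oxolane. This comes back to the route at 16.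

Step 9. Epimerisation may stall because 17 hides its ketone as a bicyclic hemiketal with the cis C6 hydroxyl, or the enolate may expel O1 from C5 (β-elimination) and re-close through the C6 hydroxyl to an isomeric oxolane. Fallback: the hydroxyl is masked during the equilibration. It sets out from 17, which TBSCl and imidazole in DMF should convert to the silyl ether F5. DBU in CH2Cl2 should equilibrate C4 to give the 4R silyl ether F6. HF·pyridine in THF should remove the silyl group under non-basic conditions. This comes back to the route at 18.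

**Further compounds**
F1 | step 4 | (3R,4S,5S)-3-[(R)-hydroxy(3,4,5-trimethoxyphenyl)methyl]-5-(d-menthyloxy)-4-[2-(3,4,5-trimethoxyphenyl)-1,3-dithian-2-yl]oxolan-2-one (syn-aldol epimer of 13) | O=C1O[C@H](O[C@H]2C[C@@H](C)CC[C@@H]2C(C)C)[C@@H](C3(c4cc(OC)c(OC)c(OC)c4)SCCCS3)[C@@H]1[C@@H](O)c1cc(OC)c(OC)c(OC)c1
F2 | step 4 | (1R,2S,3S)-2-(hydroxymethyl)-1-(3,4,5-trimethoxyphenyl)-3-[2-(3,4,5-trimethoxyphenyl)-1,3-dithian-2-yl]butane-1,4-diol (2R triol by target locants) | OC[C@@H](C1(c2cc(OC)c(OC)c(OC)c2)SCCCS1)[C@@H](CO)[C@@H](O)c1cc(OC)c(OC)c(OC)c1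
F3 | step 4 | (2S,3S)-4-hydroxy-2-(hydroxymethyl)-1-(3,4,5-trimethoxyphenyl)-3-[2-(3,4,5-trimethoxyphenyl)-1,3-dithian-2-yl]butan-1-one (keto diol, ring-chain tautomer of the C2 hemiketal) | OC[C@@H](C1(c2cc(OC)c(OC)c(OC)c2)SCCCS1)[C@@H](CO)C(=O)c1cc(OC)c(OC)c(OC)c1
F4 | step 5 | (1S,2S,3S)-2-(hydroxymethyl)-1-(3,4,5-trimethoxyphenyl)-3-[2-(3,4,5-trimethoxyphenyl)-1,3-dithian-2-yl]butane-1,4-diol (2S triol by target locants) | OC[C@@H](C1(c2cc(OC)c(OC)c(OC)c2)SCCCS1)[C@@H](CO)[C@H](O)c1cc(OC)c(OC)c(OC)c1
F5 | step 9 | (2S,3S,4S)-3-[(tert-butyldimethylsilyloxy)methyl]-4-(3,4,5-trimethoxybenzoyl)-2-(3,4,5-trimethoxyphenyl)oxolane | COc1cc(C(=O)[C@@H]2CO[C@H](c3cc(OC)c(OC)c(OC)c3)[C@@H]2CO[Si](C)(C)C(C)(C)C)cc(OC)c1OC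
F6 | step 9 | (2S,3S,4R)-3-[(tert-butyldimethylsilyloxy)methyl]-4-(3,4,5-trimethoxybenzoyl)-2-(3,4,5-trimethoxyphenyl)oxolane | COc1cc(C(=O)[C@H]2CO[C@H](c3cc(OC)c(OC)c(OC)c3)[C@@H]2CO[Si](C)(C)C(C)(C)C)cc(OC)c1OC
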